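**Retrosynthetic overview**
1. The target is a methane carrying two 3-aroyl-2,4-dihydroxy-6-methoxyphenyl groups. It is cut between the bridging CH2 and C3 of ring A (the 2,6-dihydroxy-4-methoxybenzoyl ring of the half whose other ring, B, is 2,4-dihydroxy-6-methylphenyl), as a one-carbon unit is thought to bridge two acylphloroglucinols in nature.
2. Enabling feature: the CH2 sits on C3 of ring C (the same benzoyl ring in the other half, whose second ring, D, is 4-hydroxy-2-methoxy-6-methylphenyl), ortho to the C2 hydroxyl and para to the C6 hydroxyl, so CH2–C3–C2–OH is a latent ortho-quinone methide. Ring A has two free carbons (C3, C5), equivalent by symmetry and each ortho/para to three oxygens.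
3. Rings B and D are carried as benzyl ethers, so only rings A and C are free phenols in the Mannich step and the union; the three benzyl groups fall in the last step.
4. One benzophenone (9) serves both halves. It comes from a single ortho-lithiation of 1-methoxy-3,5-bis(methoxymethoxy)benzene between the two OMOM groups, addition to 2,4-bis(benzyloxy)-6-methylbenzaldehyde and oxidation. MOM removal gives the nucleophilic half; debenzylation, 4'-O-benzylation, 2'-O-methylation and MOM removal give the precursor of the electrophilic half.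
5. No ring is formed: all four benzene rings are bought (5-methoxyresorcinol and 2,4-dihydroxy-6-methylbenzaldehyde).

Key step: step 11

Remark: the target has no stereocentre and no axis expected to be configurationally stable, so it is achiral and needs no stereocontrol; carbinol 8 is racemic and loses its stereocentre on oxidation.

**Route**

Step 1
Reactants: 1 5-methoxyresorcinol; 2 chloromethyl methyl ether
Product: 3 1-methoxy-3,5-bis(methoxymethoxy)benzene
Conditions: MOMCl (2.5 equiv), i-Pr2NEt (3 equiv), CH2Cl2, 0 °C → rt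
Reagents that add atoms: chloromethyl methyl ether (2), COCCl
Why: Williamson-type O-alkylation of both phenols; the MOM groups later direct the ortho-lithiation and can be removed with acid beside benzyl ethers.

Step 2
Reactants: 4 2,4-dihydroxy-6-methylbenzaldehyde (orcinaldehyde); 5 benzyl bromide
Product: 6 2,4-bis(benzyloxy)-6-methylbenzaldehyde
Conditions: BnBr (2.4 equiv), K2CO3 (3 equiv), DMF, 60 °C
Reagents that add atoms: benzyl bromide (5), BrCc1ccccc1
Why: Williamson ether synthesis; excess reagent and carbonate in DMF should alkylate both the free 4-OH and the hydrogen-bonded 2-OH.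

Step 3
Reactants: 3 1-methoxy-3,5-bis(methoxymethoxy)benzene; 6 2,4-bis(benzyloxy)-6-methylbenzaldehyde
Product: 8 [2,4-bis(benzyloxy)-6-methylphenyl][4-methoxy-2,6-bis(methoxymethoxy)phenyl]methanol (racemic), via 4-methoxy-2,6-bis(methoxymethoxy)phenyllithium 7 (not isolated)
Conditions: n-BuLi (1.1 equiv), THF, 0 °C; then 6, −78 °C → 0 °C; H2O
Reagents that add atoms: none
Why: Directed ortho-metalation removes the proton flanked by the two OMOM groups (cooperative chelation, OMOM being a stronger director than OMe), and the aryllithium adds 1,2 to the aldehyde; the carbinol stereocentre is racemic and is erased in step 4.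

Step 4
Reactants: 8 [2,4-bis(benzyloxy)-6-methylphenyl][4-methoxy-2,6-bis(methoxymethoxy)phenyl]methanol
Product: 9 [2,4-bis(benzyloxy)-6-methylphenyl][4-methoxy-2,6-bis(methoxymethoxy)phenyl]methanone
Conditions: Dess–Martin periodinane (1.3 equiv), CH2Cl2, 0 °C → rt
Reagents that add atoms: none
Why: Dess–Martin oxidation of a secondary diaryl carbinol to the ketone under near-neutral conditions that spare MOM and benzyl ethers.

Step 5
Reactants: 9 [2,4-bis(benzyloxy)-6-methylphenyl][4-methoxy-2,6-bis(methoxymethoxy)phenyl]methanone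
Product: 10 [2,4-bis(benzyloxy)-6-methylphenyl](2,6-dihydroxy-4-methoxyphenyl)methanone
Conditions: HCl (cat.), MeOH–THF, 40 °C
Reagents that add atoms: none
Why: Acid-catalysed transacetalisation cleaves both MOM ethers and should leave benzyl and methyl ethers untouched; the 2'-oxygen is an ether, so xanthone closure is not open.

Step 6
Reactants: 9 [2,4-bis(benzyloxy)-6-methylphenyl][4-methoxy-2,6-bis(methoxymethoxy)phenyl]methanone
Product: 11 (2,4-dihydroxy-6-methylphenyl)[4-methoxy-2,6-bis(methoxymethoxy)phenyl]methanone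
Conditions: H2 (1 atm), 10% Pd/C, EtOAc, rt
Reagents that add atoms: none
Why: Catalytic hydrogenolysis of both aryl benzyl ethers under neutral conditions that should leave the MOM acetals and the hindered, di-ortho-substituted diaryl ketone intact, freeing the two hydroxyls of the later ring D so that they can be told apart.

Step 7
Reactants: 11 (2,4-dihydroxy-6-methylphenyl)[4-methoxy-2,6-bis(methoxymethoxy)phenyl]methanone; 5 benzyl bromide
Product: 12 [4-(benzyloxy)-2-hydroxy-6-methylphenyl][4-methoxy-2,6-bis(methoxymethoxy)phenyl]methanone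
Conditions: BnBr (1.05 equiv), K2CO3 (1.1 equiv), acetone, 50 °C
Reagents that add atoms: benzyl bromide (5), BrCc1ccccc1
Why: Regioselective Williamson mono-benzylation; the 2'-OH is locked in a hydrogen bond to the ketone and is hindered, while the para 4'-OH is the more acidic and accessible one, so a mild base and one equivalent of halide should alkylate O4' only (any doubly benzylated material is 9 and re-enters the route).

Step 8
Reactants: 12 [4-(benzyloxy)-2-hydroxy-6-methylphenyl][4-methoxy-2,6-bis(methoxymethoxy)phenyl]methanone; 13 iodomethane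
Product: 14 [4-(benzyloxy)-2-methoxy-6-methylphenyl][4-methoxy-2,6-bis(methoxymethoxy)phenyl]methanone
Conditions: MeI (2 equiv), K2CO3 (2 equiv), DMF, 40 °C
Reagents that add atoms: iodomethane (13), CI
Why: Williamson O-methylation of the remaining chelated phenol with carbonate in a polar aprotic solvent; ring C is fully protected, so only O2' can react.

Step 9
Reactants: 14 [4-(benzyloxy)-2-methoxy-6-methylphenyl][4-methoxy-2,6-bis(methoxymethoxy)phenyl]methanone
Product: 15 [4-(benzyloxy)-2-methoxy-6-methylphenyl](2,6-dihydroxy-4-methoxyphenyl)methanone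
Conditions: HCl (cat.), MeOH–THF, 40 °C
Reagents that add atoms: none
Why: Acid-catalysed MOM cleavage as in step 5; the aryl methyl and benzyl ethers should survive.

Step 10
Reactants: 15 [4-(benzyloxy)-2-methoxy-6-methylphenyl](2,6-dihydroxy-4-methoxyphenyl)methanone; 16 N,N-dimethylmethyleneiminium iodide (Eschenmoser's salt)
Product: 17 [4-(benzyloxy)-2-methoxy-6-methylphenyl]{3-[(dimethylamino)methyl]-2,6-dihydroxy-4-methoxyphenyl}methanone
Conditions: 16 (1.0 equiv), CH2Cl2–MeCN, 0 °C → rt; then NaHCO3 (1 equiv, aq) to free the base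
Reagents that add atoms: N,N-dimethylmethyleneiminium iodide (16), C=[N+](C)C.[I-]
Why: Phenolic Mannich reaction with a preformed iminium salt; ring C is the only phenolic, phloroglucinol-type ring, its two free carbons are equivalent, and the protonated product is deactivated toward a second substitution.

Step 11
Reactants: 17 [4-(benzyloxy)-2-methoxy-6-methylphenyl]{3-[(dimethylamino)methyl]-2,6-dihydroxy-4-methoxyphenyl}methanone; 10 [2,4-bis(benzyloxy)-6-methylphenyl](2,6-dihydroxy-4-methoxyphenyl)methanone
Product: 19 [2,4-bis(benzyloxy)-6-methylphenyl][3-({3-[4-(benzyloxy)-2-methoxy-6-methylbenzoyl]-2,4-dihydroxy-6-methoxyphenyl}methyl)-2,6-dihydroxy-4-methoxyphenyl]methanone (tri-O-benzyl ether of the target), via ortho-quinone methide 18 (not isolated)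
Conditions: 10 (2 equiv), 1,4-dioxane, 90 °C, slow addition of 17, N2 stream; excess 10 recovered
Reagents that add atoms: none
Why: On warming, the zwitterionic Mannich base 17 (an acidic, carbonyl-conjugated C2 phenol beside the aminomethyl group) should lose dimethylamine by E1cB elimination to give ortho-quinone methide 18, and C3 of ring A of 10 (as phenol or phenolate, the liberated amine serving as base) adds to its exocyclic methylene in a conjugate, Friedel–Crafts-type addition, after which both rings re-aromatise. The closest known reaction type is the Mannich-base (ortho-quinone methide) route to unsymmetrical methylene-bridged bis-acylphloroglucinols, which copies the presumed biosynthetic bridging of two acylphloroglucinol rings by a one-carbon unit. No ring is closed and no stereocentre is formed, so only chemo- and site selectivity are needed. Site selectivity on the nucleophile is secured because rings B and D are ethers without a free hydroxyl, while the two free carbons of ring A are equivalent, each ortho to OH and OMe and para to OH. Cross-coupling over self-coupling is secured by the excess of 10 and the slow addition of 17, which keep 18 dilute so that it meets ring A of 10 before the free C5–H of ring C in 17 or 19. C-alkylation is made irreversible by re-aromatisation, whereas O-adducts and the amine adduct revert to 18.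

Step 12
Reactants: 19 tri-O-benzyl ether of the target
Product: 20 (3-{[3-(4-hydroxy-2-methoxy-6-methylbenzoyl)-2,4-dihydroxy-6-methoxyphenyl]methyl}-2,6-dihydroxy-4-methoxyphenyl)(2,4-dihydroxy-6-methylphenyl)methanone (target, achiral)
Conditions: H2 (1 atm), 10% Pd/C, EtOAc–MeOH, rt
Reagents that add atoms: none
Why: Catalytic hydrogenolysis of the three aryl benzyl ethers; the di-ortho-substituted, hydrogen-bonded diaryl ketones and the diarylmethane bridge should not be reduced under these mild conditions.

**Compound list**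
1 | 5-methoxyresorcinol | COc1cc(O)cc(O)c1 | starting material
2 | chloromethyl methyl ether | COCCl | starting material
3 | 1-methoxy-3,5-bis(methoxymethoxy)benzene | COCOc1cc(OC)cc(OCOC)c1 | intermediate
4 | 2,4-dihydroxy-6-methylbenzaldehyde | Cc1cc(O)cc(O)c1C=O | starting material
5 | benzyl bromide | BrCc1ccccc1 | starting material
6 | 2,4-bis(benzyloxy)-6-methylbenzaldehyde | Cc1cc(OCc2ccccc2)cc(OCc2ccccc2)c1C=O | intermediate
7 | 4-methoxy-2,6-bis(methoxymethoxy)phenyllithium | [Li]c1c(OCOC)cc(OC)cc1OCOC | intermediate (not isolated)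
8 | [2,4-bis(benzyloxy)-6-methylphenyl][4-methoxy-2,6-bis(methoxymethoxy)phenyl]methanol (racemic) | COCOc1cc(OC)cc(OCOC)c1C(O)c1c(C)cc(OCc2ccccc2)cc1OCc1ccccc1 | intermediate
9 | [2,4-bis(benzyloxy)-6-methylphenyl][4-methoxy-2,6-bis(methoxymethoxy)phenyl]methanone | COCOc1cc(OC)cc(OCOC)c1C(=O)c1c(C)cc(OCc2ccccc2)cc1OCc1ccccc1 | intermediate
10 | [2,4-bis(benzyloxy)-6-methylphenyl](2,6-dihydroxy-4-methoxyphenyl)methanone | COc1cc(O)c(C(=O)c2c(C)cc(OCc3ccccc3)cc2OCc2ccccc2)c(O)c1 | intermediate
11 | (2,4-dihydroxy-6-methylphenyl)[4-methoxy-2,6-bis(methoxymethoxy)phenyl]methanone | COCOc1cc(OC)cc(OCOC)c1C(=O)c1c(C)cc(O)cc1O | intermediate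
12 | [4-(benzyloxy)-2-hydroxy-6-methylphenyl][4-methoxy-2,6-bis(methoxymethoxy)phenyl]methanone | COCOc1cc(OC)cc(OCOC)c1C(=O)c1c(C)cc(OCc2ccccc2)cc1O | intermediate
13 | iodomethane | CI | starting material
14 | [4-(benzyloxy)-2-methoxy-6-methylphenyl][4-methoxy-2,6-bis(methoxymethoxy)phenyl]methanone | COCOc1cc(OC)cc(OCOC)c1C(=O)c1c(C)cc(OCc2ccccc2)cc1OC | intermediate
15 | [4-(benzyloxy)-2-methoxy-6-methylphenyl](2,6-dihydroxy-4-methoxyphenyl)methanone | COc1cc(O)c(C(=O)c2c(C)cc(OCc3ccccc3)cc2OC)c(O)c1 | intermediate
16 | N,N-dimethylmethyleneiminium iodide | C=[N+](C)C.[I-] | starting material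
17 | [4-(benzyloxy)-2-methoxy-6-methylphenyl]{3-[(dimethylamino)methyl]-2,6-dihydroxy-4-methoxyphenyl}methanone | COc1cc(O)c(C(=O)c2c(C)cc(OCc3ccccc3)cc2OC)c(O)c1CN(C)C | intermediate
18 | 2-[4-(benzyloxy)-2-methoxy-6-methylbenzoyl]-3-hydroxy-5-methoxy-6-methylidenecyclohexa-2,4-dien-1-one | C=C1C(OC)=CC(O)=C(C(=O)c2c(C)cc(OCc3ccccc3)cc2OC)C1=O | intermediate (not isolated)
19 | [2,4-bis(benzyloxy)-6-methylphenyl][3-({3-[4-(benzyloxy)-2-methoxy-6-methylbenzoyl]-2,4-dihydroxy-6-methoxyphenyl}methyl)-2,6-dihydroxy-4-methoxyphenyl]methanone | COc1cc(O)c(C(=O)c2c(C)cc(OCc3ccccc3)cc2OCc2ccccc2)c(O)c1Cc1c(OC)cc(O)c(C(=O)c2c(C)cc(OCc3ccccc3)cc2OC)c1O | intermediate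
20 | (3-{[3-(4-hydroxy-2-methoxy-6-methylbenzoyl)-2,4-dihydroxy-6-methoxyphenyl]methyl}-2,6-dihydroxy-4-methoxyphenyl)(2,4-dihydroxy-6-methylphenyl)methanone | COc1cc(O)c(C(=O)c2c(C)cc(O)cc2O)c(O)c1Cc1c(OC)cc(O)c(C(=O)c2c(C)cc(O)cc2OC)c1O | target

**Step count and risks**
Total steps: 12. Longest linear sequence: 10 steps (steps 2, 3, 4, 6, 7, 8, 9, 10, 11 and 12, from 4).

Most likely to fail:

Step 11. The transient quinone methide may be captured by the free C5–H of ring C of unreacted 17 or of product 19 (self-condensation, oligomers). Ring A of 19 may also be alkylated a second time, or the bridge may be scrambled by retro-addition under the amine. The fallback sets out from 15 and comes back at 19. Vilsmeier–Haack formylation of 15 (POCl3, DMF, MeCN, 0 °C → rt; aq NaOAc) should give 3-[4-(benzyloxy)-2-methoxy-6-methylbenzoyl]-2,4-dihydroxy-6-methoxybenzaldehyde F1. Its formyl group deactivates ring C, so the electrophilic partner can no longer attack itself. F1 and 10 would then be joined by reductive Friedel–Crafts benzylation (TFA, Et3SiH 1.5 equiv, CH2Cl2, −20 → 0 °C). Acid-catalysed hydroxyalkylation of ring A of 10 should give the diarylmethanol F2 (not isolated), which ionises and is reduced by the silane to 19.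

Step 10. A second aminomethylation may occur at the remaining free carbon of ring C, or the free base may lose dimethylamine during isolation and condense with itself. The fallback sets out from 15 and comes back at 20, using bromine as a temporary block. NBS (1.0 equiv, CH2Cl2, −78 → 0 °C) should give [4-(benzyloxy)-2-methoxy-6-methylphenyl](3-bromo-2,6-dihydroxy-4-methoxyphenyl)methanone F3, with one free carbon left on ring C. The Mannich reaction with 16 would then give [4-(benzyloxy)-2-methoxy-6-methylphenyl]{3-bromo-5-[(dimethylamino)methyl]-2,6-dihydroxy-4-methoxyphenyl}methanone F4, which cannot react twice or attack itself. Heating F4 with 10 as in step 11 should pass through the bromo ortho-quinone methide F5 (not isolated) to the bromo tri-O-benzyl dimer F6. Hydrogenolysis (H2, Pd/C, NaOAc, EtOAc–MeOH) would remove the bromine together with the three benzyl groups and give 20.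

Step 12. Cleavage of three benzyl ethers on a poorly soluble polyphenolic dimer may stall, and prolonged exposure may begin to reduce the diaryl ketones. The fallback moves the hydrogenolysis ahead of the union; it sets out from 10 and 15 and comes back at 20. Hydrogenolysis of 10 (H2, Pd/C) should give (2,4-dihydroxy-6-methylphenyl)(2,6-dihydroxy-4-methoxyphenyl)methanone F7, and that of 15 should give (2,6-dihydroxy-4-methoxyphenyl)(4-hydroxy-2-methoxy-6-methylphenyl)methanone F8. The Mannich reaction of F8 with 16 would give {3-[(dimethylamino)methyl]-2,6-dihydroxy-4-methoxyphenyl}(4-hydroxy-2-methoxy-6-methylphenyl)methanone F9. Heating F9 with excess F7 should pass through the ortho-quinone methide F10 (not isolated) to 20 directly. Selectivity then rests only on the higher nucleophilicity of the phloroglucinol-type rings A and C over the resorcinol-type rings B and D.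

**Further compounds**
F1 | step 11 | 3-[4-(benzyloxy)-2-methoxy-6-methylbenzoyl]-2,4-dihydroxy-6-methoxybenzaldehyde | COc1cc(O)c(C(=O)c2c(C)cc(OCc3ccccc3)cc2OC)c(O)c1C=O
F2 | step 11 | [2,4-bis(benzyloxy)-6-methylphenyl][3-({3-[4-(benzyloxy)-2-methoxy-6-methylbenzoyl]-2,4-dihydroxy-6-methoxyphenyl}(hydroxy)methyl)-2,6-dihydroxy-4-methoxyphenyl]methanone (racemic) | COc1cc(O)c(C(=O)c2c(C)cc(OCc3ccccc3)cc2OCc2ccccc2)c(O)c1C(O)c1c(OC)cc(O)c(C(=O)c2c(C)cc(OCc3ccccc3)cc2OC)c1O
F3 | step 10 | [4-(benzyloxy)-2-methoxy-6-methylphenyl](3-bromo-2,6-dihydroxy-4-methoxyphenyl)methanone | COc1cc(O)c(C(=O)c2c(C)cc(OCc3ccccc3)cc2OC)c(O)c1Br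
F4 | step 10 | [4-(benzyloxy)-2-methoxy-6-methylphenyl]{3-bromo-5-[(dimethylamino)methyl]-2,6-dihydroxy-4-methoxyphenyl}methanone | COc1c(Br)c(O)c(C(=O)c2c(C)cc(OCc3ccccc3)cc2OC)c(O)c1CN(C)C
F5 | step 10 | 2-[4-(benzyloxy)-2-methoxy-6-methylbenzoyl]-4-bromo-3-hydroxy-5-methoxy-6-methylidenecyclohexa-2,4-dien-1-one | C=C1C(OC)=C(Br)C(O)=C(C(=O)c2c(C)cc(OCc3ccccc3)cc2OC)C1=O
F6 | step 10 | [2,4-bis(benzyloxy)-6-methylphenyl][3-({3-[4-(benzyloxy)-2-methoxy-6-methylbenzoyl]-5-bromo-2,4-dihydroxy-6-methoxyphenyl}methyl)-2,6-dihydroxy-4-methoxyphenyl]methanone | COc1cc(O)c(C(=O)c2c(C)cc(OCc3ccccc3)cc2OCc2ccccc2)c(O)c1Cc1c(OC)c(Br)c(O)c(C(=O)c2c(C)cc(OCc3ccccc3)cc2OC)c1O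
F7 | step 12 | (2,4-dihydroxy-6-methylphenyl)(2,6-dihydroxy-4-methoxyphenyl)methanone | COc1cc(O)c(C(=O)c2c(C)cc(O)cc2O)c(O)c1
F8 | step 12 | (2,6-dihydroxy-4-methoxyphenyl)(4-hydroxy-2-methoxy-6-methylphenyl)methanone | COc1cc(O)c(C(=O)c2c(C)cc(O)cc2OC)c(O)c1
F9 | step 12 | {3-[(dimethylamino)methyl]-2,6-dihydroxy-4-methoxyphenyl}(4-hydroxy-2-methoxy-6-methylphenyl)methanone | COc1cc(O)c(C(=O)c2c(C)cc(O)cc2OC)c(O)c1CN(C)C
F10 | step 12 | 3-hydroxy-2-(4-hydroxy-2-methoxy-6-methylbenzoyl)-5-methoxy-6-methylidenecyclohexa-2,4-dien-1-one | C=C1C(OC)=CC(O)=C(C(=O)c2c(C)cc(O)cc2OC)C1=O
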